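**Assumption:** the single stereocentre (C2) is (R), as read from the SMILES; hex-5-en-1-ol, 3,5-bis(benzyloxy)benzyl bromide, oct-1-en-3-one and (−)-sparteine are bought.

**Retrosynthetic overview**
1. Target 14 ⇐ one-flask hydrogenation of enone 11 (saturates C6=C7 and removes both benzyl ethers).
2. 11 ⇐ cross-metathesis of terminal alkene 9 with oct-1-en-3-one 10 (C6=C7), so the ketone enters late and unprotected.
3. 9 ⇐ acetylation of 8 ⇐ key step: sparteine-mediated lithiation–borylation of carbamate 2 with benzylboronate 4, which forges C1–C2 and sets C2 (R) in one flask (in place of the usual chiral epoxide/aryl cuprate opening).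
4. 2 ⇐ hex-5-en-1-ol 1; 4 ⇐ 3,5-bis(benzyloxy)benzyl bromide 3.
5. No ring is formed; the only ring (the resorcinol arene) is bought.

**Route**

Step 1
Reactants: 1 hex-5-en-1-ol
Product: 2 hex-5-en-1-yl N,N-diisopropylcarbamate
Conditions: NaH, THF, 0 °C; then i-Pr2NCOCl, reflux
Reagents that add atoms: N,N-diisopropylcarbamoyl chloride, CC(C)N(C(C)C)C(Cl)=O
Why: The sodium alkoxide attacks the carbamoyl chloride (nucleophilic acyl substitution, Hoppe carbamate formation), installing the hindered group that directs α-lithiation and later serves as the leaving group.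

Step 2
Reactants: 3 3,5-bis(benzyloxy)benzyl bromide
Product: 4 2-[3,5-bis(benzyloxy)benzyl]-4,4,5,5-tetramethyl-1,3,2-dioxaborolane
Conditions: B2pin2, Pd(dba)2 (3 mol %), P(4-MeOC6H4)3 (6 mol %), KOAc, toluene, 50 °C
Reagents that add atoms: bis(pinacolato)diboron, CC1(C)OB(OC1(C)C)B1OC(C)(C)C(C)(C)O1
Why: Miyaura borylation of a benzylic halide (oxidative addition into C–Br, acetate-assisted transmetalation with B2pin2, reductive elimination); the aryl benzyl ethers are inert.

Step 3
Reactants: 2 hex-5-en-1-yl N,N-diisopropylcarbamate; 4 2-[3,5-bis(benzyloxy)benzyl]-4,4,5,5-tetramethyl-1,3,2-dioxaborolane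
Product: 8 (R)-1-[3,5-bis(benzyloxy)phenyl]hept-6-en-2-ol, via lithiated carbamate 5 (not isolated), via boronate complex 6 (not isolated), via secondary boronic ester 7 (not isolated)
Conditions: 2 (1.3 equiv), (−)-sparteine (1.3 equiv), s-BuLi (1.25 equiv), Et2O, −78 °C, 5 h; then 4 (1.0 equiv), −78 °C, 1 h; MgBr2·OEt2, −78 °C to reflux, 16 h; then 2 M NaOH, 30% H2O2, THF, 0 °C to rt
Reagents that add atoms: hydrogen peroxide, OO
Why: Hoppe–Aggarwal lithiation–borylation: s-BuLi/(−)-sparteine removes the pro-S α-proton to give configurationally stable (S)-5 (−78 °C also suppresses 5-exo carbolithiation), borylation by 4 occurs with retention, the benzyl group then migrates from B to C anti to the carbamate (1,2-metallate rearrangement, inversion), and C–B oxidation with retention gives the (R)-carbinol, expected er about 96:4 or better.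

Step 4
Reactants: 8 (R)-1-[3,5-bis(benzyloxy)phenyl]hept-6-en-2-ol
Product: 9 (R)-1-[3,5-bis(benzyloxy)phenyl]hept-6-en-2-yl acetate
Conditions: Ac2O, pyridine, DMAP (cat.), CH2Cl2, rt
Reagents that add atoms: acetic anhydride, CC(=O)OC(C)=O
Why: DMAP-catalysed O-acylation (nucleophilic catalysis) takes place at oxygen only, so the C2–O bond and the (R) configuration are untouched.

Step 5
Reactants: 9 (R)-1-[3,5-bis(benzyloxy)phenyl]hept-6-en-2-yl acetate; 10 oct-1-en-3-one (3 equiv)
Product: 11 (R,E)-1-[3,5-bis(benzyloxy)phenyl]-8-oxotridec-6-en-2-yl acetate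
Conditions: Hoveyda–Grubbs II (5 mol %), CH2Cl2, 40 °C
Reagents that add atoms: none
Why: Olefin cross-metathesis of a type I terminal alkene with a type II enone is selective for the E cross-product with loss of ethylene; the acetate and benzyl ethers are tolerated, and the alkene geometry does not matter because it is hydrogenated next.

Step 6
Reactants: 11 (R,E)-1-[3,5-bis(benzyloxy)phenyl]-8-oxotridec-6-en-2-yl acetate
Product: 14 (R)-1-(3,5-dihydroxyphenyl)-8-oxotridecan-2-yl acetate, via saturated dibenzyl ether 12 (not isolated), via monobenzyl ether 13 (not isolated)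
Conditions: H2 (1 atm), 10% Pd/C, EtOAc, rt
Reagents that add atoms: none
Why: Heterogeneous catalytic hydrogenation saturates the conjugated C=C first and then hydrogenolyses both aryl benzyl ethers, while the dialkyl ketone and the homobenzylic (not benzylic) secondary acetate are inert under these neutral conditions, so C2 is not affected.

**Compound list**
1 | hex-5-en-1-ol | C=CCCCCO | starting material
2 | hex-5-en-1-yl N,N-diisopropylcarbamate | C=CCCCCOC(=O)N(C(C)C)C(C)C | intermediate
3 | 3,5-bis(benzyloxy)benzyl bromide | BrCc1cc(OCc2ccccc2)cc(OCc2ccccc2)c1 | starting material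
4 | 2-[3,5-bis(benzyloxy)benzyl]-4,4,5,5-tetramethyl-1,3,2-dioxaborolane | CC1(C)OB(Cc2cc(OCc3ccccc3)cc(OCc3ccccc3)c2)OC1(C)C | intermediate
5 | (S)-1-lithiohex-5-en-1-yl N,N-diisopropylcarbamate, (−)-sparteine complex | C=CCCC[C@H]([Li])OC(=O)N(C(C)C)C(C)C | intermediate
6 | lithium (S)-[3,5-bis(benzyloxy)benzyl][1-(diisopropylcarbamoyloxy)hex-5-en-1-yl](pinacolato)borate | C=CCCC[C@H]([B-]1(Cc2cc(OCc3ccccc3)cc(OCc3ccccc3)c2)OC(C)(C)C(C)(C)O1)OC(=O)N(C(C)C)C(C)C.[Li+] | intermediate
7 | (R)-2-{1-[3,5-bis(benzyloxy)phenyl]hept-6-en-2-yl}-4,4,5,5-tetramethyl-1,3,2-dioxaborolane | C=CCCC[C@@H](B1OC(C)(C)C(C)(C)O1)Cc1cc(OCc2ccccc2)cc(OCc2ccccc2)c1 | intermediate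
8 | (R)-1-[3,5-bis(benzyloxy)phenyl]hept-6-en-2-ol | C=CCCC[C@H](Cc1cc(OCc2ccccc2)cc(OCc2ccccc2)c1)O | intermediate
9 | (R)-1-[3,5-bis(benzyloxy)phenyl]hept-6-en-2-yl acetate | C=CCCC[C@H](Cc1cc(OCc2ccccc2)cc(OCc2ccccc2)c1)OC(C)=O | intermediate
10 | oct-1-en-3-one | C=CC(=O)CCCCC | starting material
11 | (R,E)-1-[3,5-bis(benzyloxy)phenyl]-8-oxotridec-6-en-2-yl acetate | CCCCCC(=O)/C=C/CCC[C@H](Cc1cc(OCc2ccccc2)cc(OCc2ccccc2)c1)OC(C)=O | intermediate
12 | (R)-1-[3,5-bis(benzyloxy)phenyl]-8-oxotridecan-2-yl acetate | CCCCCC(=O)CCCCC[C@H](Cc1cc(OCc2ccccc2)cc(OCc2ccccc2)c1)OC(C)=O | intermediate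
13 | (R)-1-[3-(benzyloxy)-5-hydroxyphenyl]-8-oxotridecan-2-yl acetate | CCCCCC(=O)CCCCC[C@H](Cc1cc(O)cc(OCc2ccccc2)c1)OC(C)=O | intermediate
14 | (R)-1-(3,5-dihydroxyphenyl)-8-oxotridecan-2-yl acetate (CNP0213461.1) | CCCCCC(=O)CCCCC[C@H](Cc1cc(O)cc(O)c1)OC(C)=O | target

**Totals**
Total step count: 6.
Longest linear sequence: 5 steps (1 → 2 → 8 → 9 → 11 → 14); step 2 is a one-step side branch.

**Three steps most likely to fail, with fallbacks**

Step 3 (lithiation–borylation; risks: 5-exo carbolithiation of 5, sluggish benzyl migration, insufficient er). The fallback sets out from bromide 3 and comes back at alcohol 8. CuI-catalysed coupling of 3 with vinylmagnesium bromide (THF, 0 °C) gives 1-allyl-3,5-bis(benzyloxy)benzene F1. Epoxidation with mCPBA (CH2Cl2, NaHCO3) gives racemic 2-[3,5-bis(benzyloxy)benzyl]oxirane F2. Jacobsen hydrolytic kinetic resolution with (S,S)-(salen)Co(III)OAc (0.5 mol %, 0.55 equiv H2O) should leave (S)-2-[3,5-bis(benzyloxy)benzyl]oxirane F3. This catalyst/enantiomer pairing is taken from the simple alkyl-oxirane series and should be confirmed on F3. CuI-catalysed opening of F3 at the terminal carbon with but-3-enylmagnesium bromide (THF, −30 °C) leaves the stereocentre untouched and gives 8; the descriptor changes from S to R only because the CIP priorities change.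

Step 5 (cross-metathesis; risks: enone dimerisation, alkene isomerisation, stalled conversion). The fallback sets out from acetate 9 and comes back at enone 11. Lemieux–Johnson cleavage of the terminal alkene (OsO4 cat., NaIO4, 2,6-lutidine, dioxane/H2O) gives (R)-1-[3,5-bis(benzyloxy)phenyl]-6-oxohexan-2-yl acetate F4. Horner–Wadsworth–Emmons olefination of F4 with commercial dimethyl (2-oxoheptyl)phosphonate, CCCCCC(=O)CP(=O)(OC)OC (LiCl, i-Pr2NEt, MeCN, Masamune–Roush conditions), gives 11.

Step 2 (Pd borylation; risk: bibenzyl homocoupling of the electron-rich benzyl bromide). The fallback sets out from bromide 3 and comes back at boronate 4 through a polar organometallic route. Slow addition of 3 to Mg turnings in THF at 0 °C in the presence of 2-isopropoxy-4,4,5,5-tetramethyl-1,3,2-dioxaborolane (Barbier conditions) forms 3,5-bis(benzyloxy)benzylmagnesium bromide F5, which is trapped at boron as it forms to give 4.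

**Further compounds**
F1 | step 3 | 1-allyl-3,5-bis(benzyloxy)benzene | C=CCc1cc(OCc2ccccc2)cc(OCc2ccccc2)c1
F2 | step 3 | rac-2-[3,5-bis(benzyloxy)benzyl]oxirane | C1OC1Cc1cc(OCc2ccccc2)cc(OCc2ccccc2)c1
F3 | step 3 | (S)-2-[3,5-bis(benzyloxy)benzyl]oxirane | C1[C@H](Cc2cc(OCc3ccccc3)cc(OCc3ccccc3)c2)O1
F4 | step 5 | (R)-1-[3,5-bis(benzyloxy)phenyl]-6-oxohexan-2-yl acetate | O=CCCC[C@H](Cc1cc(OCc2ccccc2)cc(OCc2ccccc2)c1)OC(C)=O
F5 | step 2 | 3,5-bis(benzyloxy)benzylmagnesium bromide | Br[Mg]Cc1cc(OCc2ccccc2)cc(OCc2ccccc2)c1
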